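**Assumptions**
- 3'-Allyl-2',4'-dihydroxyacetophenone is treated as a catalogue chemical.
- The target SMILES decodes as (2S).
- The facial sense of the Rh step is assigned by analogy: (S)-biaryl diphosphine/Rh gives (S)-3-arylcyclohexanone, which is the same spatial face and the same descriptor here. It should be confirmed by CD on the product.

## Retrosynthetic overview
1. The target comes from its bis-MOM ether by a final mild acidic deprotection.
2. The C2–C1' bond and the only stereocentre come from a Rh(I)/chiral diphosphine 1,4-addition of a B-ring arylboronic acid to a flat 7-MOMO-8-prenylchromone.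
3. The chromone comes from enaminone cyclisation of 2-hydroxy-4-MOMO-3-prenylacetophenone, whose prenyl group is made by cross-metathesis of the 3-allyl ketone.
4. The boronic acid comes from 4-bromophenol by aqueous o,o'-diprenylation, MOM protection, and Br/Li exchange with borylation.
5. Rings A and B are purchased arenes. Ring C is the only ring built (step 4, achiral), and its C2 stereocentre is set afterwards (step 8).

## Route

**Step 1**
Reactants: 1, 3'-allyl-2',4'-dihydroxyacetophenone; 2, 2-methyl-2-butene
Product: 3, 1-[2,4-dihydroxy-3-(3-methylbut-2-enyl)phenyl]ethanone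
Conditions: Grubbs II (3 mol %), 2 / CH2Cl2 (1:1), 38 °C, sealed tube, 12 h
Reagents that add atoms: 2-methyl-2-butene, CC=C(C)C
Why: Olefin cross-metathesis of the terminal allyl arene with excess 2-methyl-2-butene converges on the trisubstituted prenyl olefin (propene is lost), tolerates the phenols and ketone, and keeps the unambiguous C3 regiochemistry of 1.

**Step 2**
Reactants: 3; 4, chloromethyl methyl ether (MOMCl)
Product: 5, 1-[2-hydroxy-4-(methoxymethoxy)-3-prenylphenyl]ethanone
Conditions: MOMCl (1.15 equiv), i-Pr2NEt (1.5 equiv), CH2Cl2, 0 °C → rt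
Reagents that add atoms: MOMCl, COCCl
Why: This Williamson-type O-alkylation is selective for the 4-OH because the 2-OH is tied up in a strong intramolecular hydrogen bond to the acetyl carbonyl.

**Step 3**
Reactants: 5; 6, N,N-dimethylformamide dimethyl acetal (DMF-DMA)
Product: 7, (E)-3-(dimethylamino)-1-[2-hydroxy-4-(methoxymethoxy)-3-prenylphenyl]prop-2-en-1-one
Conditions: DMF-DMA (2.5 equiv), toluene, 95 °C, 3 h; concentrate and use crude
Reagents that add atoms: DMF-DMA, COC(OC)N(C)C
Why: Amide-acetal condensation with the methyl ketone (enaminone formation) installs the carbon that becomes C2 under non-acidic conditions that leave the MOM and prenyl groups untouched.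

**Step 4**
Reactants: 7
Product: 8, 7-(methoxymethoxy)-8-prenyl-4H-chromen-4-one
Conditions: glacial AcOH, 80 °C, 1 h
Reagents that add atoms: none
Why: Intramolecular oxa-Michael addition followed by elimination of Me2NH on the vinylogous amide closes ring C, and AcOH is too weak to cleave the aryl MOM ether or protonate the prenyl alkene.

**Step 5**
Reactants: 9, 4-bromophenol; 10, prenyl bromide (1-bromo-3-methylbut-2-ene)
Product: 11, 4-bromo-2,6-bis(3-methylbut-2-enyl)phenol
Conditions: 10 (2.5 equiv), 2 M aq KOH (3 equiv), rt, vigorous stirring, 24 h; chromatography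
Reagents that add atoms: prenyl bromide, CC(C)=CCBr
Why: In water the phenoxide oxygen is strongly solvated, so this ambident phenoxide C-alkylation goes at the two ortho carbons (para is blocked by Br) and gives the o,o'-diprenylphenol in moderate yield.

**Step 6**
Reactants: 11; 4, MOMCl
Product: 12, 5-bromo-2-(methoxymethoxy)-1,3-bis(3-methylbut-2-enyl)benzene
Conditions: NaH (1.3 equiv), MOMCl (1.3 equiv), THF/DMF, 0 °C → rt
Reagents that add atoms: MOMCl, COCCl
Why: Williamson etherification of the fully formed sodium phenoxide overcomes the 2,6-dialkyl hindrance, and nothing else in the molecule is electrophile- or base-sensitive.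

**Step 7**
Reactants: 12; 13, triisopropyl borate
Product: 14, [4-(methoxymethoxy)-3,5-bis(3-methylbut-2-enyl)phenyl]boronic acid
Conditions: n-BuLi (1.1 equiv), THF, −78 °C, 20 min; B(Oi-Pr)3 (1.5 equiv), −78 °C → rt; sat. aq NH4Cl
Reagents that add atoms: triisopropyl borate, CC(C)OB(OC(C)C)OC(C)C; water, O
Why: Br/Li exchange at −78 °C outruns allylic-benzylic deprotonation (no ortho H is free for directed metalation), the aryllithium is trapped by the borate, and near-neutral hydrolysis preserves the MOM group.

**Step 8**
Reactants: 8; 14 (1.8 equiv)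
Product: 15, (2S)-7-(methoxymethoxy)-2-[4-(methoxymethoxy)-3,5-diprenylphenyl]-8-prenylchroman-4-one
Conditions: [RhCl(C2H4)2]2 (1.5 mol %), (S)-MeO-F12-BIPHEP (3.3 mol %), aq KOH (10 mol %), CH2Cl2/H2O (10:1), 25 °C
Reagents that add atoms: none (water supplies only H)
Why: In this Hayashi–Miyaura asymmetric 1,4-addition the aryl-Rh(I)/(S)-diphosphine complex carbometalates the Re face of C2 and water protonates the oxa-π-allyl rhodium, which sets C2 as S under near-neutral rt conditions that avoid retro-oxa-Michael racemisation and ignore the trisubstituted olefins.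

**Step 9**
Reactants: 15
Product: 16, (2S)-sophoranone [(2S)-7-hydroxy-2-(4-hydroxy-3,5-diprenylphenyl)-8-prenylchroman-4-one]
Conditions: 3 M aq HCl/MeOH (1:9), 45 °C, 1–2 h (stop at full conversion); NaHCO3 quench to pH 6
Reagents that add atoms: none
Why: Acid-catalysed acetal solvolysis removes both MOM groups faster than prenyl/phenol cycloetherification occurs, and the acidic medium avoids the base-induced chalcone ring-opening that would scramble C2.

## Compound list
| No. | Name | SMILES | Role |
|---|---|---|---|
| 1 | 3'-allyl-2',4'-dihydroxyacetophenone | CC(=O)c1ccc(O)c(CC=C)c1O | starting material |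
| 2 | 2-methyl-2-butene | CC=C(C)C | starting material |
| 3 | 2,4-dihydroxy-3-prenylacetophenone | CC(=O)c1ccc(O)c(CC=C(C)C)c1O | intermediate |
| 4 | chloromethyl methyl ether | COCCl | starting material |
| 5 | 2-hydroxy-4-(methoxymethoxy)-3-prenylacetophenone | CC(=O)c1ccc(OCOC)c(CC=C(C)C)c1O | intermediate |
| 6 | DMF dimethyl acetal | COC(OC)N(C)C | starting material |
| 7 | (E)-enaminone | CN(C)/C=C/C(=O)c1ccc(OCOC)c(CC=C(C)C)c1O | intermediate |
| 8 | 7-(methoxymethoxy)-8-prenylchromone | O=c1ccoc2c(CC=C(C)C)c(OCOC)ccc12 | intermediate |
| 9 | 4-bromophenol | Oc1ccc(Br)cc1 | starting material |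
| 10 | prenyl bromide | CC(C)=CCBr | starting material |
| 11 | 4-bromo-2,6-diprenylphenol | CC(C)=CCc1cc(Br)cc(CC=C(C)C)c1O | intermediate |
| 12 | 4-bromo-2,6-diprenylphenyl MOM ether | CC(C)=CCc1cc(Br)cc(CC=C(C)C)c1OCOC | intermediate |
| 13 | triisopropyl borate | CC(C)OB(OC(C)C)OC(C)C | starting material |
| 14 | 4-(methoxymethoxy)-3,5-diprenylphenylboronic acid | CC(C)=CCc1cc(B(O)O)cc(CC=C(C)C)c1OCOC | intermediate |
| 15 | (2S)-7,4'-bis-O-MOM-sophoranone | CC(C)=CCc1cc([C@@H]2CC(=O)c3ccc(OCOC)c(CC=C(C)C)c3O2)cc(CC=C(C)C)c1OCOC | intermediate |
| 16 | (2S)-sophoranone | CC(C)=CCc1cc([C@@H]2CC(=O)c3ccc(O)c(CC=C(C)C)c3O2)cc(CC=C(C)C)c1O | target |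

## Totals
- **Total steps:** 9. Steps 3 and 4 are telescoped without purification.
- **Longest linear sequence:** 6 (steps 1, 2, 3, 4, 8, 9). The B-ring branch is 5 (steps 5, 6, 7, 8, 9).

## Three steps most likely to fail
1. **Step 8.** The electron-rich chromone may react slowly, and protodeboronation, 1,2-over-addition or ee erosion through ring-opening may compete.
   Fallback: abandon the conjugate addition.
   - Formylate 12 (n-BuLi, then DMF).
   - Carry out a Claisen–Schmidt condensation of the aldehyde with 5.
   - Cyclise the 2'-hydroxychalcone with NaOAc to rac-15.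
   - Obtain (2S)-15 by Ru-TsDPEN transfer-hydrogenative kinetic resolution, in which the (2R)-enantiomer is reduced to the flavan-4-ol and separated.
2. **Step 5.** The yield may be low, with mixtures of mono-C-prenyl, O-prenyl and chroman by-products.
   Fallback: build the side chains by two rounds of O-allylation and aromatic Claisen rearrangement on 4-bromophenol to give 2,6-diallyl-4-bromophenol. Then run a double cross-metathesis with 2, as in step 1.
3. **Step 9.** Acid may cyclise a prenyl group onto the adjacent phenol to give a chroman, or may cause partial racemisation.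
   Fallback: change the protecting-group strategy to silyl ethers. Use TBS on 11, and swap MOM for TBS at the achiral chromone stage of 8. The final unmasking then uses buffered fluoride (Et3N·3HF or TBAF/AcOH), so the chiral prenyl-phenol system never sees a Brønsted acid.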